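**Plan**
- Retrosynthetic cuts: the depside C(=O)–O bond between ring A and ring B, the O–CH3 bond at C2 of ring B, the benzylic CH2–C(=O) bond of the ring A side chain, and the C1–C6 and C2–C3 bonds of ring B.
- Enabling feature: ring B carries oxygens at C2 and C4, the carboxyl at C1 and the pentyl group at C6. That is a 6-pentyl-2,4-dioxocyclohexane-1-carboxylate minus two hydrogens, a ring that one enone and one malonate can assemble.
- Forward order: ring B is closed first (Michael, then Claisen) and aromatized. Ring A is bought as an arene, its side chain is attached by lateral lithiation and acylation, and the ketone is masked as a dioxolane.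
- Joining: the halves are esterified at the unchelated 4-hydroxyl of ring B, the chelated 2-hydroxyl is methylated, the ketone is released and the benzyl ester is hydrogenolysed.
- Stereochemistry: the target has no stereocentre. The two sp3 centres made in the annulation (C1, C6) are erased by the aromatization.

Key step: step 1

Remark on the chemistry: 4 is drawn as one enantiomer of the racemic trans compound and as one enol form of the 2,4-dione; enolates and other salts of numbered compounds are not numbered apart from them, and amide 7 is taken as a catalogue compound.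

**Step 1**
Reactants: 1 (E)-non-3-en-2-one; 2 dibenzyl malonate
Product: 4 rac-trans-benzyl 2-hydroxy-4-oxo-6-pentylcyclohex-2-ene-1-carboxylate, via dibenzyl 2-(2-oxononan-4-yl)malonate 3 (not isolated)
Conditions: NaH (1.1 equiv), BnOH (10 mol%), THF, 0 °C → reflux; aq. HCl
Reagents that add atoms: none
Why: The sodium enolate of 2 adds in Michael fashion to C4 of enone 1 and so forms the future C1–C6 bond of ring B (adduct 3); benzyloxide-mediated proton exchange then makes the methyl-ketone enolate available, whose carbon attacks one benzyl ester in a Claisen (Dieckmann-type) condensation that forms C2–C3 and expels benzyl alkoxide. The closest known reaction type is the malonate/alkenyl methyl ketone Michael–Dieckmann annulation that gives 6-alkyl-2,4-dioxocyclohexanecarboxylates from dimethyl malonate and NaOMe; only the ester group differs here, and NaH with catalytic BnOH keeps the alkoxide matched to the benzyl esters. The six-membered ring closes in a 6-(enolendo)-exo-trig mode, both enolate carbons becoming ring atoms. C6 is set in the conjugate addition and C1 in the ring closure; C1 stays epimerizable between the ester and the enolized ketone, so the diequatorial trans racemate should prevail, and since step 2 erases both centres their configuration is of no consequence. The step needs site selectivity between the two ketone enolates and ring size secures it, the internal enolate being able to close only a four-membered ring; the soft malonate anion adds 1,4 and not 1,2, and irreversible deprotonation of the acidic 1,3-dione by the released benzyloxide pulls the equilibria to 4.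

**Step 2**
Reactants: 4 rac-trans-benzyl 2-hydroxy-4-oxo-6-pentylcyclohex-2-ene-1-carboxylate
Product: 5 benzyl 2,4-dihydroxy-6-pentylbenzoate
Conditions: I2 (20 mol%), DMSO, 80 °C
Reagents that add atoms: none
Why: Iodine-catalysed oxidative aromatization, in which α-iodination of the enolized dione and loss of HI introduce the missing unsaturation at C6, enolization then gives the resorcinol, DMSO reoxidizes HI to I2, and both sp3 centres of 4 vanish.

**Step 3**
Reactants: 6 methyl 2,4-dimethoxy-6-methylbenzoate; 7 N-methoxy-N-methylhexanamide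
Product: 9 methyl 2,4-dimethoxy-6-(2-oxoheptyl)benzoate, via Weinreb hemiaminal lithium alkoxide 8 (not isolated)
Conditions: LiN(iPr)2 (LDA, 1.3 equiv), THF, −78 °C; then 7, −78 °C; aq. NH4Cl
Reagents that add atoms: none
Why: Lateral (benzylic) lithiation of the ortho-toluate followed by a Weinreb ketone synthesis, in which the ester-stabilized benzylic anion is acylated only once because the chelated tetrahedral adduct 8 persists until the quench, which also keeps any ketone enolate from cyclizing onto the neighbouring ester in the flask.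

**Step 4**
Reactants: 9 methyl 2,4-dimethoxy-6-(2-oxoheptyl)benzoate
Product: 10 methyl 2,4-dimethoxy-6-[(2-pentyl-1,3-dioxolan-2-yl)methyl]benzoate
Conditions: Me3SiOCH2CH2OSiMe3, Me3SiOSO2CF3 (5 mol%), CH2Cl2, −78 → −20 °C; pyridine quench
Reagents that add atoms: 1,2-bis(trimethylsilyloxy)ethane, C[Si](C)(C)OCCO[Si](C)(C)C
Why: Noyori ketalization under aprotic low-temperature conditions converts the ketone into its dioxolane without the hot protic acid that would lactonize the keto ester to an isocoumarin, and the masked ketone can then no longer enolize toward an ester during steps 5 to 7.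

**Step 5**
Reactants: 10 methyl 2,4-dimethoxy-6-[(2-pentyl-1,3-dioxolan-2-yl)methyl]benzoate
Product: 11 2,4-dimethoxy-6-[(2-pentyl-1,3-dioxolan-2-yl)methyl]benzoic acid
Conditions: KOH, DMSO–H2O, 80 °C; then cold dilute HCl to pH 4
Reagents that add atoms: potassium hydroxide, [K+].[OH-]
Why: Saponification of a di-ortho-substituted methyl benzoate needs hot hydroxide in a dipolar solvent, which the base-stable dioxolane and the aryl methyl ethers tolerate, and cold acidification to pH 4 should free the acid without opening the ketal.

**Step 6**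
Reactants: 5 benzyl 2,4-dihydroxy-6-pentylbenzoate; 11 2,4-dimethoxy-6-[(2-pentyl-1,3-dioxolan-2-yl)methyl]benzoic acid
Product: 12 benzyl 4-({2,4-dimethoxy-6-[(2-pentyl-1,3-dioxolan-2-yl)methyl]benzoyl}oxy)-2-hydroxy-6-pentylbenzoate
Conditions: DCC (1.2 equiv), 4-(dimethylamino)pyridine (20 mol%), CH2Cl2, 0 °C → rt
Reagents that add atoms: none
Why: Steglich esterification, selective for the 4-hydroxyl of 5 because the 2-hydroxyl is held in a hydrogen bond to the benzyl ester carbonyl and is flanked by it, while the neutral conditions leave the dioxolane intact.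

**Step 7**
Reactants: 12 benzyl 4-({2,4-dimethoxy-6-[(2-pentyl-1,3-dioxolan-2-yl)methyl]benzoyl}oxy)-2-hydroxy-6-pentylbenzoate
Product: 13 benzyl 4-({2,4-dimethoxy-6-[(2-pentyl-1,3-dioxolan-2-yl)methyl]benzoyl}oxy)-2-methoxy-6-pentylbenzoate
Conditions: MeI, K2CO3, DMF, 40 °C
Reagents that add atoms: iodomethane, CI
Why: Williamson ether synthesis on the chelated phenol, in which the depside ester is shielded by its two ortho substituents against the phenoxide and, with the ketone masked, no enolate can be C-methylated or expel the ring B phenoxide.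

**Step 8**
Reactants: 13 benzyl 4-({2,4-dimethoxy-6-[(2-pentyl-1,3-dioxolan-2-yl)methyl]benzoyl}oxy)-2-methoxy-6-pentylbenzoate
Product: 14 benzyl 4-{[2,4-dimethoxy-6-(2-oxoheptyl)benzoyl]oxy}-2-methoxy-6-pentylbenzoate
Conditions: 1 M aq. HCl, THF, rt
Reagents that add atoms: water, O
Why: Acid-catalysed ketal hydrolysis of a dialkyl dioxolane proceeds in dilute acid at room temperature, where the hindered aryl ester and the benzyl ester should not be cleaved.

**Step 9**
Reactants: 14 benzyl 4-{[2,4-dimethoxy-6-(2-oxoheptyl)benzoyl]oxy}-2-methoxy-6-pentylbenzoate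
Product: 15 4-{[2,4-dimethoxy-6-(2-oxoheptyl)benzoyl]oxy}-2-methoxy-6-pentylbenzoic acid
Conditions: H2 (1 atm), 10% Pd/C, EtOAc, rt
Reagents that add atoms: none
Why: Catalytic hydrogenolysis of the benzyl ester frees the acid under neutral conditions that leave the aryl ester, the aliphatic ketone and the methyl ethers untouched.

**Compound list**
1 | (E)-non-3-en-2-one | CCCCC/C=C/C(C)=O | starting material
2 | dibenzyl malonate | O=C(CC(=O)OCc1ccccc1)OCc1ccccc1 | starting material
3 | dibenzyl 2-(2-oxononan-4-yl)malonate (racemic Michael adduct, present as its sodium salt) | CCCCCC(CC(C)=O)C(C(=O)OCc1ccccc1)C(=O)OCc1ccccc1 | intermediate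
4 | rac-trans-benzyl 2-hydroxy-4-oxo-6-pentylcyclohex-2-ene-1-carboxylate (one enantiomer drawn) | CCCCC[C@@H]1CC(=O)C=C(O)[C@H]1C(=O)OCc1ccccc1 | intermediate
5 | benzyl 2,4-dihydroxy-6-pentylbenzoate | CCCCCc1cc(O)cc(O)c1C(=O)OCc1ccccc1 | intermediate
6 | methyl 2,4-dimethoxy-6-methylbenzoate | COC(=O)c1c(C)cc(OC)cc1OC | starting material
7 | N-methoxy-N-methylhexanamide | CCCCCC(=O)N(C)OC | starting material
8 | methyl 2-{2-hydroxy-2-[methoxy(methyl)amino]heptyl}-4,6-dimethoxybenzoate (racemic tetrahedral Weinreb adduct, present as its lithium alkoxide) | CCCCCC(O)(Cc1cc(OC)cc(OC)c1C(=O)OC)N(C)OC | intermediate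
9 | methyl 2,4-dimethoxy-6-(2-oxoheptyl)benzoate | CCCCCC(=O)Cc1cc(OC)cc(OC)c1C(=O)OC | intermediate
10 | methyl 2,4-dimethoxy-6-[(2-pentyl-1,3-dioxolan-2-yl)methyl]benzoate | CCCCCC1(Cc2cc(OC)cc(OC)c2C(=O)OC)OCCO1 | intermediate
11 | 2,4-dimethoxy-6-[(2-pentyl-1,3-dioxolan-2-yl)methyl]benzoic acid | CCCCCC1(Cc2cc(OC)cc(OC)c2C(=O)O)OCCO1 | intermediate
12 | benzyl 4-({2,4-dimethoxy-6-[(2-pentyl-1,3-dioxolan-2-yl)methyl]benzoyl}oxy)-2-hydroxy-6-pentylbenzoate | CCCCCc1cc(OC(=O)c2c(CC3(CCCCC)OCCO3)cc(OC)cc2OC)cc(O)c1C(=O)OCc1ccccc1 | intermediate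
13 | benzyl 4-({2,4-dimethoxy-6-[(2-pentyl-1,3-dioxolan-2-yl)methyl]benzoyl}oxy)-2-methoxy-6-pentylbenzoate | CCCCCc1cc(OC(=O)c2c(CC3(CCCCC)OCCO3)cc(OC)cc2OC)cc(OC)c1C(=O)OCc1ccccc1 | intermediate
14 | benzyl 4-{[2,4-dimethoxy-6-(2-oxoheptyl)benzoyl]oxy}-2-methoxy-6-pentylbenzoate | CCCCCC(=O)Cc1cc(OC)cc(OC)c1C(=O)Oc1cc(CCCCC)c(C(=O)OCc2ccccc2)c(OC)c1 | intermediate
15 | 4-{[2,4-dimethoxy-6-(2-oxoheptyl)benzoyl]oxy}-2-methoxy-6-pentylbenzoic acid | CCCCCC(=O)Cc1cc(OC)cc(OC)c1C(=O)Oc1cc(CCCCC)c(C(=O)O)c(OC)c1 | target

Total step count: 9. Longest linear sequence: 7 steps (steps 3, 4, 5, 6, 7, 8, 9 from compound 6).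

**Steps most likely to fail**

Step 1. In THF the adduct 3 rests as its malonate anion, so equilibration to the methyl-ketone enolate and the Claisen closure may be slow, and retro-Michael cleavage or a second conjugate addition may compete. The fallback sets out from 1 and commercial dimethyl malonate with NaOMe in refluxing MeOH, the alkoxide-matched protic medium in which this annulation is classically run. It should pass through dimethyl 2-(2-oxononan-4-yl)malonate F1 to rac-trans-methyl 2-hydroxy-4-oxo-6-pentylcyclohex-2-ene-1-carboxylate F2. Aromatization with I2 in DMSO would give methyl 2,4-dihydroxy-6-pentylbenzoate F3. Saponification (aq. KOH, MeOH, reflux under N2, cold acidification so the free acid is never heated) would give 2,4-dihydroxy-6-pentylbenzoic acid F4. Carboxylate-selective benzylation (BnBr, KHCO3, DMF, rt) comes back to the route at 5.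

Step 6. Acyl transfer from the crowded O-acylisourea of the di-ortho-substituted acid may be slow enough that rearrangement to the N-acylurea overtakes esterification. The fallback sets out from 11 and activates it separately under neutral conditions with 1-chloro-N,N,2-trimethylprop-1-en-1-amine in CH2Cl2, giving 2,4-dimethoxy-6-[(2-pentyl-1,3-dioxolan-2-yl)methyl]benzoyl chloride F5. Acylation of 5 with F5 (Et3N, catalytic 4-(dimethylamino)pyridine, CH2Cl2, 0 °C) comes back to the route at 12.

Step 2. Once the electron-rich resorcinol ring has formed, electrophilic iodination of it may compete with the dehydrogenation, or the sequence may stall after the first iodination. The fallback sets out from 4 and uses a halogen-free dehydrogenation. Double O-silylation (Me3SiOSO2CF3, Et3N, CH2Cl2, 0 °C) should give benzyl 6-pentyl-2,4-bis(trimethylsilyloxy)cyclohexa-1,3-diene-1-carboxylate F6. DDQ in toluene would abstract hydride from the saturated edge of the ring and give benzyl 6-pentyl-2,4-bis(trimethylsilyloxy)benzoate F7. Desilylation with dilute HCl in THF comes back to the route at 5.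

**Further compounds**
F1 | step 1 | dimethyl 2-(2-oxononan-4-yl)malonate | CCCCCC(CC(C)=O)C(C(=O)OC)C(=O)OC
F2 | step 1 | rac-trans-methyl 2-hydroxy-4-oxo-6-pentylcyclohex-2-ene-1-carboxylate | CCCCC[C@@H]1CC(=O)C=C(O)[C@H]1C(=O)OC
F3 | step 1 | methyl 2,4-dihydroxy-6-pentylbenzoate | CCCCCc1cc(O)cc(O)c1C(=O)OC
F4 | step 1 | 2,4-dihydroxy-6-pentylbenzoic acid | CCCCCc1cc(O)cc(O)c1C(=O)O
F5 | step 6 | 2,4-dimethoxy-6-[(2-pentyl-1,3-dioxolan-2-yl)methyl]benzoyl chloride | CCCCCC1(Cc2cc(OC)cc(OC)c2C(=O)Cl)OCCO1
F6 | step 2 | benzyl 6-pentyl-2,4-bis(trimethylsilyloxy)cyclohexa-1,3-diene-1-carboxylate (racemic) | CCCCCC1CC(O[Si](C)(C)C)=CC(O[Si](C)(C)C)=C1C(=O)OCc1ccccc1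
F7 | step 2 | benzyl 6-pentyl-2,4-bis(trimethylsilyloxy)benzoate | CCCCCc1cc(O[Si](C)(C)C)cc(O[Si](C)(C)C)c1C(=O)OCc1ccccc1
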